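**Retrosynthetic overview**
1. The target comes from a 5-ene hydroxyquinone by acetylation and a shift of the alkene into conjugation, with C5–H set by equilibration. That quinone comes from a tetracyclic resorcinol by oxidation at C11. Ring C is bought as an arene that already carries C10.
2. Ring B closes last. C7–C8 forms by Friedel–Crafts attack on the allyl cation of a C5 vinyl carbinol; C6–C7 come from vinylmagnesium bromide, and C5 is the bridging ketone of a bicyclic keto lactone.
3. Key disconnection: ring A and the δ-lactone are cut together (C1–C10, C10–C20, O–C19), back to an acyclic chloro β-keto ester plus formaldehyde.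
4. Only quaternary C4 is set by a reagent (valine-enamine alkylation). C10 follows because only the cis hydroxy ester can lactonise. C5 follows by equilibration.
5. Ring order: C (purchased), then A + lactone (one operation), then B.

Assumption: 4-isopropyl-3,5-dimethoxybenzaldehyde, the bulk aldehyde used to make tapinarof, is purchased. Abietane numbering (C1–C20) is used for positions.

**Step 1**
Reactants: 1 4-isopropyl-3,5-dimethoxybenzaldehyde
Product: 2 (4-isopropyl-3,5-dimethoxyphenyl)acetonitrile
Conditions: TosMIC, KOtBu, DME, −40 °C; then MeOH, reflux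
Reagents that add atoms: p-toluenesulfonylmethyl isocyanide (TosMIC), Cc1ccc(cc1)S(=O)(=O)C[N+]#[C-]
Why: Van Leusen reductive cyanation, in which the TosMIC anion adds to the aldehyde and methanolysis of the opened oxazoline expels sulfinate and formate, turns ArCHO into ArCH2CN (C10–C5) in one pot and works well for electron-rich benzaldehydes; no stereocentre is formed.

**Step 2**
Reactants: 2 (4-isopropyl-3,5-dimethoxyphenyl)acetonitrile, 3 methyl 2-bromopropanoate (racemic)
Product: 4 methyl 4-(4-isopropyl-3,5-dimethoxyphenyl)-2-methyl-3-oxobutanoate (racemic)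
Conditions: Zn dust (Me3SiCl-activated), THF, reflux, slow addition of 3; then 3 M HCl, rt
Reagents that add atoms: water, O
Why: Blaise reaction, in which the zinc enolate of 3 adds to the nitrile faster than it deprotonates it when kept dilute and acid hydrolysis of the zinc enaminate gives the β-keto ester; C4 is still racemic and enolisable.

**Step 3**
Reactants: 4 methyl 4-(4-isopropyl-3,5-dimethoxyphenyl)-2-methyl-3-oxobutanoate, 5 L-valine tert-butyl ester (free base)
Product: 6 tert-butyl N-[(Z)-1-(4-isopropyl-3,5-dimethoxyphenyl)-4-methoxy-3-methyl-4-oxobut-2-en-2-yl]-L-valinate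
Conditions: BF3·OEt2 (cat.), toluene, reflux, Dean–Stark trap
Reagents that add atoms: none
Why: Acid-catalysed enamine condensation with azeotropic water removal gives only the ester-conjugated, N–H···O=C hydrogen-bonded Z-enamino ester, which erases the racemic C4 centre and attaches the auxiliary.

**Step 4**
Reactants: 6 tert-butyl N-[(Z)-1-(4-isopropyl-3,5-dimethoxyphenyl)-4-methoxy-3-methyl-4-oxobut-2-en-2-yl]-L-valinate, 7 1-chloro-3-iodopropane
Product: 9 methyl (S)-2-(3-chloropropyl)-4-(4-isopropyl-3,5-dimethoxyphenyl)-2-methyl-3-oxobutanoate, via alkylated ketimine 8 (not isolated)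
Conditions: LiN(iPr)2, toluene, −78 °C; (Me2N)3PO (1 equiv), 7, −55 to −20 °C; then 1 M HCl, THF, 0 °C
Reagents that add atoms: water, O
Why: Auxiliary-controlled alkylation of a chelated lithio-enamine (valine ester method for α-alkyl β-keto esters), in which lithium is held by the nitrogen and the valine ester carbonyl, the isopropyl group screens one face of C4=C5 and only the C–I end of 7 reacts, should set quaternary C4 as S, but I could not confirm which sense the (Me2N)3PO variant gives for this substrate; the sense reverses on changing the external ligand to THF, so either enantiomer is reachable from L-valine, and mild hydrolysis returns the auxiliary.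

**Step 5** (key step)
Reactants: 9 methyl (S)-2-(3-chloropropyl)-4-(4-isopropyl-3,5-dimethoxyphenyl)-2-methyl-3-oxobutanoate
Product: 12 (1S,5R)-5-(4-isopropyl-3,5-dimethoxyphenyl)-1-methyl-3-oxabicyclo[3.3.1]nonane-2,9-dione, via 2-arylcyclohexanone 10 (not isolated), via cis-hydroxymethyl ketone 11 (not isolated)
Conditions: KOtBu (1.05 equiv), NaI (0.2 equiv), THF, 0 °C to rt; then (CH2O)n (3 equiv), 1,8-diazabicyclo[5.4.0]undec-7-ene (0.3 equiv), rt
Reagents that add atoms: formaldehyde (from paraformaldehyde), C=O
Why: In this domino enolate alkylation, crossed aldol and lactonisation, the soft benzylic enolate closes ring A by an allowed 6-(enolendo)-exo-tet C-alkylation, ketone 10 then adds reversibly to formaldehyde on both faces, and only epimer 11, whose CH2O− lies 1,3-cis to the ester, can lactonise, so retro-aldol funnels all material into 12 and C4 dictates C10 (R).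

**Step 6**
Reactants: 12 (1S,5R)-5-(4-isopropyl-3,5-dimethoxyphenyl)-1-methyl-3-oxabicyclo[3.3.1]nonane-2,9-dione
Product: 13 (1S,5R,9S)-9-ethenyl-9-hydroxy-5-(4-isopropyl-3,5-dimethoxyphenyl)-1-methyl-3-oxabicyclo[3.3.1]nonan-2-one
Conditions: CH2=CHMgBr, LaCl3·2LiCl (0.3 equiv), THF, −78 °C; quench with water at −78 °C
Reagents that add atoms: vinylmagnesium bromide, C=C[Mg]Br
Why: This is a Lewis-acid-assisted Grignard 1,2-addition of a small sp2 nucleophile to a non-enolisable bridging ketone that is more electrophilic than the neopentyl lactone, with the cold quench preventing retro-aldol, and attack over the flatter lactone bridge gives the 9S alcohol, a centre that is erased in the next step.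

**Step 7**
Reactants: 13 (1S,5R,9S)-9-ethenyl-9-hydroxy-5-(4-isopropyl-3,5-dimethoxyphenyl)-1-methyl-3-oxabicyclo[3.3.1]nonan-2-one
Product: 15 (4S,10S)-12,14-dihydroxyabieta-5,8,11,13-tetraen-19,20-olide, via tetracyclic dimethyl ether 14 (not isolated)
Conditions: BBr3 (6 equiv), CH2Cl2, −78 °C to rt; then water
Reagents that add atoms: none
Why: In this intramolecular Friedel–Crafts allylation followed by aryl methyl ether cleavage, BBr3 ionises the tertiary allylic alcohol, the cation has no β-hydrogen to lose, its CH2 terminus is attacked by either of the two equivalent ring positions (ortho and para to OMe) to close ring B as the 5-ene, and warming removes both methyl groups; no new stereocentre is formed.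

**Step 8**
Reactants: 15 (4S,10S)-12,14-dihydroxyabieta-5,8,11,13-tetraen-19,20-olide
Product: 16 (4S,10R)-12-hydroxy-11,14-dioxoabieta-5,8,12-trien-19,20-olide
Conditions: (KSO3)2NO (2.5 equiv), KH2PO4 buffer, acetone/water, rt
Reagents that add atoms: potassium nitrosodisulfonate (KSO3)2NO, [K+].[K+].[O]N(S(=O)(=O)[O-])S(=O)(=O)[O-]
Why: Teuber oxidation of a 2-alkylresorcinol places oxygen on the only free ring carbon (C11, para to the C14 hydroxyl) and gives the 2-hydroxy-3-isopropyl-1,4-benzoquinone directly, leaving lactone and alkene untouched.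

**Step 9**
Reactants: 16 (4S,10R)-12-hydroxy-11,14-dioxoabieta-5,8,12-trien-19,20-olide
Product: 18 (4S,5R,10R)-12-acetoxy-11,14-dioxoabieta-6,8,12-trien-19,20-olide (target), via 5-ene acetate 17 (not isolated)
Conditions: Ac2O, Et3N, 4-(dimethylamino)pyridine (cat.), CH2Cl2, 0 °C; then 1,8-diazabicyclo[5.4.0]undec-7-ene (0.2 equiv), rt, argon
Reagents that add atoms: acetic anhydride, CC(=O)OC(C)=O
Why: In this O-acetylation followed by a base-mediated prototropic shift, the C7 hydrogens are allylic and vinylogous to the C11 carbonyl, the extended enolate is reprotonated at C5 to give the quinone-conjugated 6-ene, and under equilibration C6 sits equatorial on ring A and axial over the lactone ring, which has fewer syn-axial hydrogens, so the trans A/B isomer (5R) should be favoured.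

**Compound list**
1 | 4-isopropyl-3,5-dimethoxybenzaldehyde | COc1cc(C=O)cc(OC)c1C(C)C | starting material
2 | (4-isopropyl-3,5-dimethoxyphenyl)acetonitrile | COc1cc(CC#N)cc(OC)c1C(C)C | intermediate
3 | methyl 2-bromopropanoate (racemic) | COC(=O)C(C)Br | starting material
4 | methyl 4-(4-isopropyl-3,5-dimethoxyphenyl)-2-methyl-3-oxobutanoate (racemic) | COC(=O)C(C)C(=O)Cc1cc(OC)c(C(C)C)c(OC)c1 | intermediate
5 | L-valine tert-butyl ester | CC(C)[C@H](N)C(=O)OC(C)(C)C | starting material
6 | Z-enamino ester of 4 and 5 | COC(=O)/C(C)=C(/Cc1cc(OC)c(C(C)C)c(OC)c1)N[C@@H](C(C)C)C(=O)OC(C)(C)C | intermediate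
7 | 1-chloro-3-iodopropane | ClCCCI | starting material
8 | alkylated ketimine (C4 S, not isolated) | ClCCC[C@](C)(C(=O)OC)C(Cc1cc(OC)c(C(C)C)c(OC)c1)=N[C@@H](C(C)C)C(=O)OC(C)(C)C | intermediate
9 | methyl (S)-2-(3-chloropropyl)-4-(4-isopropyl-3,5-dimethoxyphenyl)-2-methyl-3-oxobutanoate | ClCCC[C@](C)(C(=O)OC)C(=O)Cc1cc(OC)c(C(C)C)c(OC)c1 | intermediate
10 | methyl (1S)-3-(4-isopropyl-3,5-dimethoxyphenyl)-1-methyl-2-oxocyclohexane-1-carboxylate, both C3 epimers (not isolated) | COc1cc(cc(OC)c1C(C)C)C1CCC[C@](C)(C(=O)OC)C1=O | intermediate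
11 | methyl (1S,3R)-3-(hydroxymethyl)-3-(4-isopropyl-3,5-dimethoxyphenyl)-1-methyl-2-oxocyclohexane-1-carboxylate (not isolated) | COc1cc(cc(OC)c1C(C)C)[C@@]1(CO)CCC[C@](C)(C(=O)OC)C1=O | intermediate
12 | (1S,5R)-5-(4-isopropyl-3,5-dimethoxyphenyl)-1-methyl-3-oxabicyclo[3.3.1]nonane-2,9-dione | COc1cc(cc(OC)c1C(C)C)[C@]12CCC[C@](C)(C(=O)OC1)C2=O | intermediate
13 | (1S,5R,9S)-9-ethenyl-9-hydroxy-5-(4-isopropyl-3,5-dimethoxyphenyl)-1-methyl-3-oxabicyclo[3.3.1]nonan-2-one | COc1cc(cc(OC)c1C(C)C)[C@]12CCC[C@](C)(C(=O)OC1)[C@]2(O)C=C | intermediate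
14 | (4S,10S)-12,14-dimethoxyabieta-5,8,11,13-tetraen-19,20-olide (not isolated) | CC(C)c1c(OC)c2c(cc1OC)[C@]13CCC[C@](C)(C(=O)OC1)C3=CC2 | intermediate
15 | (4S,10S)-12,14-dihydroxyabieta-5,8,11,13-tetraen-19,20-olide | CC(C)c1c(O)c2c(cc1O)[C@]13CCC[C@](C)(C(=O)OC1)C3=CC2 | intermediate
16 | (4S,10R)-12-hydroxy-11,14-dioxoabieta-5,8,12-trien-19,20-olide | OC1=C(C(C)C)C(=O)C2=C(C1=O)[C@]13CCC[C@](C)(C(=O)OC1)C3=CC2 | intermediate
17 | (4S,10R)-12-acetoxy-11,14-dioxoabieta-5,8,12-trien-19,20-olide (not isolated) | CC(=O)OC1=C(C(C)C)C(=O)C2=C(C1=O)[C@]13CCC[C@](C)(C(=O)OC1)C3=CC2 | intermediate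
18 | (4S,5R,10R)-12-acetoxy-11,14-dioxoabieta-6,8,12-trien-19,20-olide | CC(=O)OC1=C(C(C)C)C(=O)C2=C(C1=O)[C@]13CCC[C@](C)(C(=O)OC1)[C@@H]3C=C2 | target

**Step count and risks**
Total step count: 9. Longest linear sequence: 9 (1 to 18).

The steps most likely to fail are 5, 6 and 9.

In step 5 the enolate may alkylate on oxygen to give a benzylidene tetrahydropyran, or the non-enolisable β-keto ester may cleave by retro-Claisen. The fallback gives up the alkylative closure and makes ring A by one-carbon ring expansion.
- It sets out from 1. Condensation with TsNHNH2 gives the N-tosylhydrazone F1.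
- NaOMe with gentle warming releases the aryldiazomethane F2.
- Under Sc(OTf)3 catalysis in toluene at −78 °C, F2 inserts into methyl (S)-1-methyl-2-oxocyclopentane-1-carboxylate F3. F3 is made from commercial methyl 2-oxocyclopentanecarboxylate and MeI under N-[4-(trifluoromethyl)benzyl]cinchonidinium or -cinchoninium bromide/KOH phase transfer (pseudoenantiomer chosen for the S configuration of F3).
- The ring CH2 should migrate rather than the ester-bearing quaternary carbon.
- The fallback comes back to the route at 10, now isolated. The formaldehyde half of step 5 then carries 10 to 12.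

In step 6 the ketone lies between two quaternary bridgeheads and may resist the vinyl reagent, or the adduct may fragment. The fallback sets out from 12 and uses the slimmest carbon nucleophile. HC≡CMgBr with LaCl3·2LiCl gives the propargylic alcohol F4. Semi-hydrogenation (H2, Pd/CaCO3 poisoned by Pb(OAc)2, quinoline) comes back at 13.

In step 9 the extended enolate may be acetylated on oxygen or oxidised, or C5 may equilibrate poorly. The fallback moves the alkene shift to the arene stage, where it is the classical change of a 1,4-dihydronaphthalene into a 1,2-dihydronaphthalene.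
- It sets out from 13. Catalytic CF3SO3H in CH2Cl2 gives 14, now isolated.
- KOtBu in DMSO, followed by an acidic work-up that recloses any opened lactone, gives the conjugated 6-ene dimethyl ether F5.
- BBr3 gives the 6-ene resorcinol F6.
- (KSO3)2NO gives the 12-hydroxy 6-ene quinone F7.
- Ac2O/pyridine comes back at 18.

**Further compounds**
F1 | step 5 | N'-(4-isopropyl-3,5-dimethoxybenzylidene)-4-methylbenzenesulfonohydrazide | COc1cc(/C=N/NS(=O)(=O)c2ccc(C)cc2)cc(OC)c1C(C)C
F2 | step 5 | 5-(diazomethyl)-2-isopropyl-1,3-dimethoxybenzene | COc1cc(C=[N+]=[N-])cc(OC)c1C(C)C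
F3 | step 5 | methyl (S)-1-methyl-2-oxocyclopentane-1-carboxylate | C1CC[C@](C)(C(=O)OC)C1=O
F4 | step 6 | (1S,5R,9S)-9-ethynyl-9-hydroxy-5-(4-isopropyl-3,5-dimethoxyphenyl)-1-methyl-3-oxabicyclo[3.3.1]nonan-2-one | COc1cc(cc(OC)c1C(C)C)[C@]12CCC[C@](C)(C(=O)OC1)[C@]2(O)C#C
F5 | step 9 | (4S,5R,10R)-12,14-dimethoxyabieta-6,8,11,13-tetraen-19,20-olide | CC(C)c1c(OC)c2c(cc1OC)[C@]13CCC[C@](C)(C(=O)OC1)[C@@H]3C=C2
F6 | step 9 | (4S,5R,10R)-12,14-dihydroxyabieta-6,8,11,13-tetraen-19,20-olide | CC(C)c1c(O)c2c(cc1O)[C@]13CCC[C@](C)(C(=O)OC1)[C@@H]3C=C2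
F7 | step 9 | (4S,5R,10R)-12-hydroxy-11,14-dioxoabieta-6,8,12-trien-19,20-olide | OC1=C(C(C)C)C(=O)C2=C(C1=O)[C@]13CCC[C@](C)(C(=O)OC1)[C@@H]3C=C2
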